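**Retrosynthetic overview** (gibberellane numbering C1–C19 of the target is used for every intermediate)
1. Target ⇐ 16-nor-ketone 16 (C17 by Lombardo methylenation) ⇐ Δ2-ene lactone 15 (OsO4 from the β-face).
2. Ring A of 15 ⇐ dearomatising Birch reductive C-methylation of the ring-A benzamide in tetracyclic aryl acid 13 (sets C4), then acid-triggered amide-to-lactone closure across Δ5(10) (sets C5 and C10, releases the auxiliary).
3. 13 ⇐ C7 by amide-directed benzylic lithiation/CO2; 11β-OH by exo hydride delivery; ring D ⇐ 5-exo cyclisation of a dioxolan-2-yl radical onto a cyclohexenone (C13–C16; C16 arrives ketal-protected).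
4. Ring B ⇐ intramolecular Pd ketone α-arylation (C9–C10); quaternary C8 ⇐ Cu-catalysed asymmetric conjugate addition to a 3-benzylcyclohexenone made from o-toluamide 3 and 3-ethoxycyclohexenone.
5. Ring order: A (bought as arene) and C (bought) → B → D → A dearomatised and bridged by the lactone.

Assumption: the facial sense of the chiral ligand in step 3 is taken by analogy with the parent reaction; the enantiomeric ligand would be used if that sense proved opposite. The enantiomer of the prolinol-ether auxiliary is chosen to deliver the 4β-methyl product in step 9.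

**Step 1**
Reactants: 1 3-bromo-2-methylbenzoic acid; 2 chiral 2-(methoxymethyl)pyrrolidine (enantiomer chosen for the C4 configuration of 14)
Product: 3 (3-bromo-2-methylphenyl)[2-(methoxymethyl)pyrrolidin-1-yl]methanone
Conditions: SOCl2, cat. DMF, PhMe, 70 °C; then 2, Et3N, CH2Cl2, 0 °C to rt
Reagents that add atoms: none
Why: Acid chloride amidation installs the tertiary amide that later serves as lateral-metalation director, Birch activating group, chiral auxiliary and lactone precursor.

**Step 2**
Reactants: 3 auxiliary o-toluamide; 4 3-ethoxycyclohex-2-en-1-one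
Product: 6 3-{[2-bromo-6-(auxiliary-carbonyl)phenyl]methyl}cyclohex-2-en-1-one, via carbinol adduct 5 (not isolated)
Conditions: LiN(i-Pr)2, THF, −78 °C; 4, −78 to 0 °C; then 2 M HCl, rt
Reagents that add atoms: water, O
Why: Lateral lithiation of the o-toluamide methyl group and Stork–Danheiser 1,2-addition/hydrolytic transposition give the β-benzyl enone (C6–C8 bond), with no stereocentre formed.

**Step 3**
Reactants: 6 β-benzyl enone; 7 (1,3-dioxolan-2-ylmethyl)magnesium bromide
Product: 8 (3R)-3-{[2-bromo-6-(auxiliary-carbonyl)phenyl]methyl}-3-(1,3-dioxolan-2-ylmethyl)cyclohexan-1-one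
Conditions: Cu(OTf)2 (3 mol %), chiral C2-symmetric imidazolinium chloride (carbene precursor, 4 mol %), 7 (1.3 equiv), Et2O, −30 °C; aq. NH4Cl
Reagents that add atoms: none
Why: Cu-catalysed asymmetric conjugate addition of a Grignard reagent to a β-substituted cyclohexenone (Alexakis type) creates the quaternary C8 under ligand control, and the bound auxiliary makes the minor C8 epimer a separable diastereomer.

**Step 4**
Reactants: 8 bromoaryl ketone
Product: 9 cis-fused hexahydrofluoren-4-one (rings A, B, C; C9–C10 bond made; 9-H cis to the C8 dioxolanylmethyl arm)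
Conditions: Pd(OAc)2 (5 mol %), P(t-Bu)3·HBF4 (10 mol %), NaOt-Bu (1.5 equiv), PhMe, 80 °C
Reagents that add atoms: none
Why: Intramolecular Buchwald–Hartwig ketone α-arylation through zerovalent palladium can only close the five-membered ring B at C9, and the epimerisable α-aryl ketone settles in the strongly preferred cis ring fusion, which fixes C9 relative to C8.

**Step 5**
Reactants: 9 tricyclic ketone
Product: 10 tricyclic enone (C11 ketone, C12=C13)
Conditions: Pd(O2CCF3)2 (5 mol %), DMSO (10 mol %), O2 (1 atm), EtOAc, 60 °C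
Reagents that add atoms: none
Why: Stahl aerobic dehydrogenation proceeds by β-hydride elimination from a divalent palladium enolate, which is possible only toward C12–C13 because C8 is quaternary and C10 is aromatic.

**Step 6**
Reactants: 10 acetal-tethered enone
Product: 11 tetracyclic A-aromatic ketone (ring D closed; C16 as spiro-1,3-dioxolane; C11 ketone)
Conditions: (t-BuO)3SiSH (10 mol %), t-BuON=NOt-Bu (5 mol %), PhH, 60 °C
Reagents that add atoms: none
Why: Thiol-catalysed radical-chain cycloisomerisation (polarity-reversal catalysis): the nucleophilic dioxolan-2-yl radical adds 5-exo to the enone β-carbon C13 from the only face its tether can reach, which sets C13 and delivers C16 already ketal-protected.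

**Step 7**
Reactants: 11 tetracyclic ketone
Product: 12 11β-alcohol
Conditions: NaBH4, CeCl3·7H2O, MeOH, −40 °C
Reagents that add atoms: none
Why: Luche-type hydride reduction occurs from the exo face (side of the one-carbon C14 bridge), because the endo face is blocked by the C15–C16 bridge and its ketal oxygen, giving the axial 11β-OH cis to 9-H.

**Step 8**
Reactants: 12 11β-alcohol
Product: 13 7-oic acid (6β-CO2H)
Conditions: s-BuLi (2.3 equiv), TMEDA, THF, −78 °C; CO2; 1 M HCl
Reagents that add atoms: carbon dioxide, O=C=O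
Why: Amide-directed lateral (benzylic) lithiation at C6 and carboxylation from the β-face, anti to the pseudo-axial C14 bridge, give the pseudo-axial 6β-acid, which is also the face that avoids the peri amide.

**Step 9**
Reactants: 13 tetracyclic aryl acid
Product: 15 11β-hydroxy-16-oxo-17-norgibberell-2-en-7-oic acid 19,10-lactone, via diene amide 14 (not isolated)
Conditions: KOt-Bu (2 equiv), THF; K (2.2 equiv), NH3(l), −78 °C; MeI (1.5 equiv), −78 °C; evaporate NH3; then CF3CO2H–CH2Cl2 (1:3), 0 °C to rt; H2O
Reagents that add atoms: iodomethane, CI; water, O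
Why: Schultz-type Birch reductive alkylation breaks the aromaticity of ring A (1,4-reduction to the amide enolate, then C-methylation at C4 on the β-face under control of the prolinol-ether auxiliary), and the acid then protonates C5 of the tetrasubstituted Δ5(10) alkene anti to attack of the amide oxygen at C10, so that hydrolysis gives the 19,10-lactone with 5β-H (the only arrangement with a cis-fused lactone/ring B), frees the auxiliary and unmasks the C16 ketone.

**Step 10**
Reactants: 15 Δ2-ene lactone
Product: 16 2β,3β,11β-trihydroxy-16-oxo-17-norgibberellan-7-oic acid 19,10-lactone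
Conditions: OsO4 (2 mol %), NMO (1.5 equiv), acetone–H2O (4:1), rt
Reagents that add atoms: osmium tetroxide, O=[Os](=O)(=O)=O (catalytic oxygen carrier); N-methylmorpholine N-oxide, C[N+]1([O-])CCOCC1; water, O
Why: Upjohn syn-dihydroxylation of the only alkene takes place on the exo β-face of the bicyclic lactone, opposite the lactone bridge, giving the cis-2β,3β-diol.

**Step 11**
Reactants: 16 nor-ketone triol acid
Product: 17 target, 2β,3β,11β-trihydroxygibberell-16-en-7-oic acid 19,10-lactone (CNP0322347.1)
Conditions: Zn, CH2Br2, TiCl4 (pre-formed reagent, excess), THF–CH2Cl2, 0 °C to rt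
Reagents that add atoms: dibromomethane, BrCBr
Why: Lombardo methylenation converts the C16 ketone into the exocyclic methylene under non-basic conditions, so the base-labile 3-hydroxy lactone and C6 are not epimerised and no stereocentre is touched.

**Compound list**
1 | 3-bromo-2-methylbenzoic acid | Cc1c(Br)cccc1C(=O)O | starting material
2 | 2-(methoxymethyl)pyrrolidine (one enantiomer; the auxiliary, free or bound, is drawn without stereodescriptors throughout) | COCC1CCCN1 | starting material
3 | (3-bromo-2-methylphenyl)[2-(methoxymethyl)pyrrolidin-1-yl]methanone | Cc1c(Br)cccc1C(=O)N1CCCC1COC | intermediate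
4 | 3-ethoxycyclohex-2-en-1-one | CCOC1=CC(=O)CCC1 | starting material
5 | 1-{[2-bromo-6-(auxiliary-carbonyl)phenyl]methyl}-3-ethoxycyclohex-2-en-1-ol (both carbinol epimers; not isolated) | CCOC1=CC(O)(Cc2c(Br)cccc2C(=O)N3CCCC3COC)CCC1 | intermediate
6 | 3-{[2-bromo-6-({2-(methoxymethyl)pyrrolidin-1-yl}carbonyl)phenyl]methyl}cyclohex-2-en-1-one | O=C1C=C(Cc2c(Br)cccc2C(=O)N3CCCC3COC)CCC1 | intermediate
7 | (1,3-dioxolan-2-ylmethyl)magnesium bromide | Br[Mg]CC1OCCO1 | starting material
8 | (3R)-3-(arylmethyl)-3-(1,3-dioxolan-2-ylmethyl)cyclohexan-1-one (aryl = 2-bromo-6-auxiliary-carbonylphenyl; C8 set) | O1CCOC1C[C@@]2(CCCC(=O)C2)Cc3c(Br)cccc3C(=O)N4CCCC4COC | intermediate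
9 | cis-fused 9a-(1,3-dioxolan-2-ylmethyl)-8-(auxiliary-carbonyl)-1,2,3,4a,9,9a-hexahydrofluoren-4-one (4a-H cis to the 9a arm; C8, C9 as in target) | O1CCOC1C[C@]23CCCC(=O)[C@H]2c4cccc(C(=O)N5CCCC5COC)c4C3 | intermediate
10 | the same tricycle with C12=C13 (fluoren-4-one 2,3-ene) | O1CCOC1C[C@]23CC=CC(=O)[C@H]2c4cccc(C(=O)N5CCCC5COC)c4C3 | intermediate
11 | A-aromatic 17-norgibbane: ring-A C4 auxiliary amide, C6 = CH2, C11 ketone, C16 spiro-1,3-dioxolane, 9β-H, natural C8/C13 bicyclo[3.2.1]octane | O1CCOC12C[C@]34C[C@H]2CC(=O)[C@H]3c5cccc(C(=O)N6CCCC6COC)c5C4 | intermediate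
12 | 11β-alcohol of 11 (OH axial, syn to the C15–C16 bridge) | O1CCOC12C[C@]34C[C@H]2C[C@H](O)[C@H]3c5cccc(C(=O)N6CCCC6COC)c5C4 | intermediate
13 | 6β-carboxylic acid (C7) of 12 | O1CCOC12C[C@]34C[C@H]2C[C@H](O)[C@H]3c5cccc(C(=O)N6CCCC6COC)c5[C@@H]4C(=O)O | intermediate
14 | Birch diene: 4β-methyl, 4α-auxiliary amide, Δ2 and Δ5(10), otherwise as 13 (not isolated) | O1CCOC12C[C@]34C[C@H]2C[C@H](O)[C@H]3C5CC=C[C@@](C)(C(=O)N6CCCC6COC)C=5[C@@H]4C(=O)O | intermediate
15 | 11β-hydroxy-16-oxo-17-norgibberell-2-en-7-oic acid 19,10-lactone (5β-H, 10α-O) | O=C1C[C@]23C[C@H]1C[C@H](O)[C@H]2[C@@]12CC=C[C@@](C)(C(=O)O1)[C@H]2[C@@H]3C(=O)O | intermediate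
16 | 2β,3β,11β-trihydroxy-16-oxo-17-norgibberellan-7-oic acid 19,10-lactone | O=C1C[C@]23C[C@H]1C[C@H](O)[C@H]2[C@@]12C[C@H](O)[C@H](O)[C@@](C)(C(=O)O1)[C@H]2[C@@H]3C(=O)O | intermediate
17 | 2β,3β,11β-trihydroxygibberell-16-en-7-oic acid 19,10-lactone (CNP0322347.1) | C=C1C[C@]23C[C@H]1C[C@H](O)[C@H]2[C@@]12C[C@H](O)[C@H](O)[C@@](C)(C(=O)O1)[C@H]2[C@@H]3C(=O)O | target

**Step count**
Total: 11 steps. Longest linear sequence: 11 steps (from 1; compounds 2, 4 and 7 are bought).

**Three steps most likely to fail**

Step 9. The methyl group must enter syn to the pseudo-axial 6β-carboxylate, which sits 1,3 to C4 and shields that face, so the auxiliary has to win a mismatched case. O-methylation and cationic hydride shifts during lactonisation are further risks. The fallback sets out from 13 and returns at 15. Diazomethane-type esterification (TMSCHN2) gives the 6β-methyl ester F1. Deprotonation with LiN(i-Pr)2 and kinetic protonation of the ester enolate from the open β-face gives the 6-epi methyl ester F2, whose C7 is pseudo-equatorial and whose axial β-substituent is now hydrogen. LiBH4 reduces it to the 6-epi 7-alcohol F3. The same Birch reductive methylation, now matched between substrate and auxiliary, gives the diene amide F4, and the same acid treatment gives the lactone alcohol F5. TEMPO/PhI(OAc)2 oxidation followed by DBU equilibration gives the thermodynamically preferred 6β-aldehyde F6, and NaClO2 oxidation returns 15.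

Step 3. The β-alkoxy Grignard reagent may eliminate or simply deprotonate the benzylic γ-CH2 of 6, and its enantioselectivity is unproven. The fallback sets out from 6 and returns at 8. A copper–carbene catalysed asymmetric conjugate addition (Cu(OTf)2, chiral N-heterocyclic carbene) of (E)-Me3SiCH=CH–Al(i-Bu)2, made from ethynyltrimethylsilane and i-Bu2AlH, gives the β-silylvinyl ketone F7. m-CPBA converts the vinylsilane into the epoxysilane F8. TsOH with ethylene glycol (1.1 equiv) opens the epoxysilane to the aldehyde oxidation level and acetalises it chemoselectively next to the hindered ring ketone, returning 8.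

Step 6. The bridging 5-exo radical closure competes with unproductive hydrogen abstraction at the benzylic and amide α-positions. The fallback sets out from 10 and returns at 11. Aqueous HCl in THF frees the aldehyde F9. An intramolecular Stetter reaction with a thiazolium-derived carbene gives the 11,16-diketone F10. Ethylene glycol/PPTS ketalises the less hindered cyclopentanone carbonyl and returns 11.

**Further compounds**
F1 | step 9 | 6β-methyl ester of 13 | O1CCOC12C[C@]34C[C@H]2C[C@H](O)[C@H]3c5cccc(C(=O)N6CCCC6COC)c5[C@@H]4C(=O)OC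
F2 | step 9 | 6-epi methyl ester (6α-CO2Me) | O1CCOC12C[C@]34C[C@H]2C[C@H](O)[C@H]3c5cccc(C(=O)N6CCCC6COC)c5[C@H]4C(=O)OC
F3 | step 9 | 6-epi 7-alcohol (6α-CH2OH) | O1CCOC12C[C@]34C[C@H]2C[C@H](O)[C@H]3c5cccc(C(=O)N6CCCC6COC)c5[C@H]4CO
F4 | step 9 | diene amide from F3 (4β-methyl, 4α-amide, Δ2, Δ5(10)) | O1CCOC12C[C@]34C[C@H]2C[C@H](O)[C@H]3C5CC=C[C@@](C)(C(=O)N6CCCC6COC)C=5[C@H]4CO
F5 | step 9 | 6-epi 7,11β-dihydroxy-16-oxo-17-norgibberell-2-ene 19,10-lactone | O=C1C[C@]23C[C@H]1C[C@H](O)[C@H]2[C@@]12CC=C[C@@](C)(C(=O)O1)[C@H]2[C@H]3CO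
F6 | step 9 | 6β-aldehyde (7-al) of the same lactone | O=C1C[C@]23C[C@H]1C[C@H](O)[C@H]2[C@@]12CC=C[C@@](C)(C(=O)O1)[C@H]2[C@@H]3C=O
F7 | step 3 | 3-(arylmethyl)-3-[(E)-2-(trimethylsilyl)vinyl]cyclohexan-1-one, C8 as in 8 | C[Si](C)(C)/C=C/[C@@]2(CCCC(=O)C2)Cc3c(Br)cccc3C(=O)N4CCCC4COC
F8 | step 3 | trans-epoxysilane of F7 (epoxide diastereomers) | C[Si](C)(C)C1OC1[C@@]2(CCCC(=O)C2)Cc3c(Br)cccc3C(=O)N4CCCC4COC
F9 | step 6 | aldehyde enone (C8-CH2CHO arm) from 10 | O=CC[C@]23CC=CC(=O)[C@H]2c4cccc(C(=O)N5CCCC5COC)c4C3
F10 | step 6 | A-aromatic 11,16-diketone | O=C1C[C@]23C[C@H]1CC(=O)[C@H]2c4cccc(C(=O)N5CCCC5COC)c4C3
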